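## Structural features

The target (28) is an open-chain tetraester of four hydroxy acids joined head to tail: (R)-3,4-dihydroxybutanoic acid, (R)-3-hydroxybutanoic acid, 2,4-dihydroxy-6-[(R)-2-hydroxypropyl]benzoic acid and (S)-3-hydroxybutanoic acid. The chain ends in a free 1,2-diol on one side and a free carboxylic acid on the other. The only ring is the tetrasubstituted benzene: C1 carries the ester carbonyl, C2 and C4 free phenols, and C6 the CH2–CH(CH3)–O–acyl chain. The four stereocentres are isolated secondary carbinol carbons, none adjacent to another, so none can control another and each must come from its own source. Three of them are CH3–CH(O)–CH2 units (R, R, S). Fragile points are the three β-acyloxy ester units (E1cB loss of carboxylate), the terminal 3,4-dihydroxybutanoate (γ-lactonisation by the primary hydroxyl, acyl shift), the free phenols, and the aryl ester, which a free side-chain hydroxyl would attack to close a six-membered lactone. The real difficulty is the aryl ester: a benzoate flanked by two ortho substituents, bound to a secondary, elimination-prone alcohol, which must be made while two phenols, three other esters, an acid and a diol are kept apart. The key step exploits the fact that the carboxyl carbon, ring carbons C1 to C6, the benzylic CH2, the carbinol CH and its CH3 form one unbranched C10 chain oxygenated on alternate carbons. This chain is a pentaketide whose last four carbons are those of (R)-3-hydroxybutanoate, so the ring bond C1–C6 and the ester C(=O)–O bond can both be made from an open-chain acylketene.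

## Logic of the disconnections

In one sentence: 21 is thermolysed to a ketene that acylates 23 and is then cyclo-aromatised, so that the benzene ring and its hindered ester arise in one operation. The route most chemists would draw first, esterification of a preformed protected benzoic acid, does not fit this sentence.

28 to 27: the three O–CH2Ph bonds (one ester, two ethers) are cut. All protection falls in one neutral hydrogenolysis, which is needed because 28 tolerates neither acid (γ-lactonisation of the diol ester) nor base (β-elimination). The demand is that 27 carries only benzyl-type protection and that its phenols are already free.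

27 to 21 and 23: the aryl ester C(=O)–O bond to the (S)-carbinol and the ring bond C1–C6 are cut. The arene is unravelled to the 3,5,7-trioxo ester 25, which is the adduct of 23 with the ketene 24, and 24 is masked as the dioxinone in 21. The ester is thereby formed at an unhindered sp carbon before any ortho substituent exists, the phenols appear unprotected, and the side-chain oxygen is already acylated and cannot lactonise. A ring with four esters reduces to a linear chain and a C4 hydroxy ester. The forward step needs intermolecular capture of the ketene, aldol closure in the C2-to-C7 sense, and survival of every β-acyloxy group.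

21 to 19, then to 17 and 11: the C–C bond between chain carbons C6 and C7 (later the aromatic C5–C6 bond) is cut. C7 to C10 are the four carbons of an (R)-3-acyloxybutanoyl group, so the side-chain stereocentre comes from the hydroxybutanoate pool. An allyl carboxylate on C6 makes this carbon the site of soft enolisation and is removed afterwards (19 to 20 to 21). The demand is C-acylation without strong base and without elimination in the β-acyloxy acid chloride 18.

17 to 15 and 14, and 14 to 12 and 13: the bond between the dioxinone CH2 and the ketone carbon is cut (crossed Claisen of the dienolate of 15 with 16). 14 comes from alcoholysis of 12 by 13. The demand is γ-selective C-acylation.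

11 to 9 and 7, and 9 to 6 and 7: two ester C(=O)–O bonds are cut in turn. The same building block 7 is used twice, and its tert-butyl ester is cleaved by acid without touching benzyl ethers. The demand is acylation of a β-hydroxy ester without dehydration and activation of β-oxygenated acids without elimination.

6 to 4, 3, and then 1 and 2: the carboxyl carbon is traced to a terminal alkene (oxidative cleavage) and the C–C bond next to the carbinol to an epoxide opening. The (R) centre and one benzyl ether are bought with 1. The demand is attack at the terminal epoxide carbon only.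

23 to 22: the benzyl–oxygen bond of the ester is cut (carboxylate alkylation). The (S) centre is bought.

## Other disconnections considered

Alternative 1: The first idea is to cut the three alkyl ester C–O bonds and keep the arene as a preformed, protected block A1. The forward key step is esterification of A1 with 23 by acyl activation, or with the enantiomer of 23 under Mitsunobu inversion, to give A2. Desilylation, acylation with 11 and hydrogenolysis would follow. The carboxyl of A1 lies between two ortho substituents, so acyl activation should be slow while the β-hydroxy ester partner can dehydrate. After desilylation the side-chain hydroxyl is placed for six-membered lactonisation onto the aryl ester with loss of the hydroxybutanoate. Two phenol protecting groups and a silyl group must be put on and removed, and A1 needs its own chiral C3 source and several steps. The chosen plan forms the same ester at a ketene carbon and delivers the phenols free.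

Alternative 2: The aryl ester bond is cut, but the aromatic unit is taken as the lactone A3. The forward key step is ring-opening transesterification of A3 by the alkoxide of 23, with trapping of the released secondary alkoxide by 18 in the same flask. Opening a six-membered aryl lactone with a secondary alkoxide is uphill and reversible. The alkoxide of 23 is prone to retro-aldol cleavage and elimination. The released alkoxide is ideally placed to re-close, which should outrun bimolecular acylation. Both phenols would still need protection, so nothing is gained in steps.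

Alternative 3: Two ring bonds (C1–C2 and C5–C6) are cut. The forward key step is Diels–Alder addition of the ynoate A4 to the diene A5, followed by retro-Diels–Alder loss of ethylene and desilylation to 27. The regiochemistry is right in principle, since the ester-bearing alkyne carbon joins the oxygenated diene terminus. The extrusion, however, needs temperatures well above those of the chosen step, at which the homopropargylic acyloxy ynoate can isomerise to an allenoate and eliminate. A4 also needs its own esterification of an alkynoic acid with 23 and a separate chiral homopropargylic alcohol, so the side-chain stereocentre no longer comes from the hydroxybutanoate pool and the route is not shorter.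

Key step: step 13

Assumption: the polycarbonyl compounds 17, 19 to 21 and 24 to 26 are written as keto tautomers although they should exist largely as enols. The doubly activated methine of 19 and 20 and the two sp3 ring centres of 26 are configurationally labile and carry no descriptor.

## Route

Step 1
Reactants: 1 (R)-benzyl glycidyl ether; 2 vinylmagnesium bromide
Product: 3 (R)-1-(benzyloxy)pent-4-en-2-ol
Conditions: CuI (10 mol%), THF, −40 to 0 °C; then sat. aq NH4Cl
Reagents that add atoms: none
Why: Copper-catalysed SN2 opening of a terminal epoxide by a Grignard reagent occurs at the unsubstituted CH2; the carbinol C–O bond is not touched, so the (R) centre of 1 becomes C2 of 3, the later C3 of the dihydroxybutanoyl unit.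

Step 2
Reactants: 3 (R)-1-(benzyloxy)pent-4-en-2-ol
Product: 4 (R)-4,5-bis(benzyloxy)pent-1-ene
Conditions: NaH, BnBr, TBAI (cat.), THF/DMF, 0 °C to rt
Reagents that add atoms: benzyl bromide, BrCc1ccccc1
Why: Williamson ether synthesis on the sodium alkoxide; no bond to the stereocentre is broken.

Step 3
Reactants: 4 (R)-4,5-bis(benzyloxy)pent-1-ene
Product: 6 (R)-3,4-bis(benzyloxy)butanoic acid, via aldehyde 5 (not isolated)
Conditions: OsO4 (2 mol%), NaIO4, 2,6-lutidine, dioxane/H2O, rt; then NaClO2, NaH2PO4, 2-methyl-2-butene, t-BuOH/H2O, 0 °C to rt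
Reagents that add atoms: osmium tetroxide, O=[Os](=O)(=O)=O, with sodium periodate, [Na+].[O-]I(=O)(=O)=O (aldehyde oxygen); sodium chlorite, [Na+].[O-]Cl=O (carboxyl oxygen)
Why: Lemieux–Johnson cleavage removes the terminal CH2 as formaldehyde, and Pinnick oxidation of the crude β-benzyloxy aldehyde gives the acid under buffered conditions that should not cause β-elimination; benzyl ethers are inert to both oxidants.

Step 4
Reactants: 6 (R)-3,4-bis(benzyloxy)butanoic acid; 7 tert-butyl (R)-3-hydroxybutanoate
Product: 8 tert-butyl (R)-3-{[(R)-3,4-bis(benzyloxy)butanoyl]oxy}butanoate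
Conditions: EDC·HCl, DMAP (cat.), CH2Cl2, 0 °C to rt
Reagents that add atoms: none
Why: Steglich esterification (carbodiimide activation, DMAP acyl transfer); the alcohol C–O bond is kept, so both (R) centres are carried over.

Step 5
Reactants: 8 tert-butyl (R)-3-{[(R)-3,4-bis(benzyloxy)butanoyl]oxy}butanoate
Product: 9 (R)-3-{[(R)-3,4-bis(benzyloxy)butanoyl]oxy}butanoic acid
Conditions: TFA/CH2Cl2 (1:4), 0 °C to rt
Reagents that add atoms: none
Why: Acidolysis of a tert-butyl ester through the tert-butyl cation; benzyl ethers and the secondary alkyl ester should be stable to TFA at room temperature.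

Step 6
Reactants: 9 (R)-3-{[(R)-3,4-bis(benzyloxy)butanoyl]oxy}butanoic acid; 7 tert-butyl (R)-3-hydroxybutanoate
Product: 10 tert-butyl (R)-3-{[(R)-3-{[(R)-3,4-bis(benzyloxy)butanoyl]oxy}butanoyl]oxy}butanoate
Conditions: EDC·HCl, DMAP (cat.), CH2Cl2, 0 °C to rt
Reagents that add atoms: none
Why: Second Steglich esterification; a catalytic amount of DMAP at low temperature limits E1cB loss of carboxylate from the activated β-acyloxy acid, and the new (R) unit is the one that later becomes the aryl side chain.

Step 7
Reactants: 10 tert-butyl (R)-3-{[(R)-3-{[(R)-3,4-bis(benzyloxy)butanoyl]oxy}butanoyl]oxy}butanoate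
Product: 11 (R)-3-{[(R)-3-{[(R)-3,4-bis(benzyloxy)butanoyl]oxy}butanoyl]oxy}butanoic acid
Conditions: TFA/CH2Cl2 (1:4), 0 °C to rt
Reagents that add atoms: none
Why: Acidolysis of the tert-butyl ester as in step 5; no stereocentre is affected.

Step 8
Reactants: 12 Meldrum's acid; 13 allyl alcohol
Product: 14 allyl hydrogen malonate
Conditions: PhMe, 100 °C
Reagents that add atoms: none
Why: Alcoholysis of Meldrum's acid: the alcohol opens the ring at an acyl carbon and acetone is lost, which gives the malonic half ester.

Step 9
Reactants: 14 allyl hydrogen malonate; 15 2,2,6-trimethyl-4H-1,3-dioxin-4-one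
Product: 17 allyl 4-(2,2-dimethyl-4-oxo-4H-1,3-dioxin-6-yl)-3-oxobutanoate, via allyl malonyl chloride 16 (not isolated)
Conditions: 14, (COCl)2, DMF (cat.), CH2Cl2, 0 °C to rt, evaporate; 15, LiHMDS (excess), THF, −78 °C, then 16, −78 °C; aq HCl
Reagents that add atoms: none
Why: Acid chloride formation with the Vilsmeier-type catalyst, then crossed Claisen condensation (γ-C-acylation) of the lithium dienolate of 15; the excess of dienolate and base takes up the acidic protons of 16 and of the product.

Step 10
Reactants: 11 (R)-3-{[(R)-3-{[(R)-3,4-bis(benzyloxy)butanoyl]oxy}butanoyl]oxy}butanoic acid; 17 allyl 4-(2,2-dimethyl-4-oxo-4H-1,3-dioxin-6-yl)-3-oxobutanoate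
Product: 19 allyl (5R)-5-({(R)-3-{[(R)-3,4-bis(benzyloxy)butanoyl]oxy}butanoyl}oxy)-2-[(2,2-dimethyl-4-oxo-4H-1,3-dioxin-6-yl)acetyl]-3-oxohexanoate, via acid chloride 18 (not isolated)
Conditions: 11, 1-chloro-N,N,2-trimethylprop-1-en-1-amine, CH2Cl2, 0 °C to rt; then added to 17, MgCl2, pyridine, CH2Cl2, 0 °C to rt
Reagents that add atoms: none
Why: The α-chloroenamine (Ghosez's reagent) gives 18 under neutral conditions, and magnesium chloride/pyridine soft enolisation forms the chelated magnesium enolate of the β-keto ester unit of 17, which is C-acylated at the carbon between ketone and allyl ester; no strong base is present, so the β-acyloxy groups and the three (R) centres should persist.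

Step 11
Reactants: 19 allyl (5R)-5-({(R)-3-{[(R)-3,4-bis(benzyloxy)butanoyl]oxy}butanoyl}oxy)-2-[(2,2-dimethyl-4-oxo-4H-1,3-dioxin-6-yl)acetyl]-3-oxohexanoate
Product: 21 (R)-7-(2,2-dimethyl-4-oxo-4H-1,3-dioxin-6-yl)-4,6-dioxoheptan-2-yl (R)-3-{[(R)-3,4-bis(benzyloxy)butanoyl]oxy}butanoate, via β-keto acid 20 (not isolated)
Conditions: Pd(PPh3)4 (5 mol%), morpholine, THF, 0 °C to rt
Reagents that add atoms: none
Why: Tsuji–Trost deallylation (π-allylpalladium, morpholine as allyl acceptor) frees the β-keto acid 20, which should lose CO2 at room temperature to leave the 1,3-diketone; the dioxinone and the alkyl esters are not affected by palladium(0).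

Step 12
Reactants: 22 (S)-3-hydroxybutanoic acid
Product: 23 benzyl (S)-3-hydroxybutanoate
Conditions: KHCO3, BnBr, DMF, rt
Reagents that add atoms: benzyl bromide, BrCc1ccccc1
Why: SN2 O-alkylation of the carboxylate; hydrogen carbonate does not deprotonate the hydroxyl, and the stereocentre is untouched.

Step 13
Reactants: 21 (R)-7-(2,2-dimethyl-4-oxo-4H-1,3-dioxin-6-yl)-4,6-dioxoheptan-2-yl (R)-3-{[(R)-3,4-bis(benzyloxy)butanoyl]oxy}butanoate; 23 benzyl (S)-3-hydroxybutanoate (excess)
Product: 27 benzyl (S)-3-({2-[(R)-2-({(R)-3-{[(R)-3,4-bis(benzyloxy)butanoyl]oxy}butanoyl}oxy)propyl]-4,6-dihydroxybenzoyl}oxy)butanoate, via acylketene 24 (not isolated), via triketo ester 25 (not isolated), via aldol adduct 26 (not isolated)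
Conditions: PhMe, 110 °C (sealed tube); then Cs2CO3, i-PrOH/CH2Cl2, 0 °C to rt; then HCl in i-PrOH, rt
Reagents that add atoms: none
Why: Heating 21 causes a retro-[4+2] (retro-hetero-Diels–Alder) loss of acetone to give acylketene 24, whose sp carbon is acylated by the secondary hydroxyl of 23 through a six-membered hydrogen-bonded transition state to give the 3,5,7-trioxo ester 25; the carbinol C–O bond of 23 is not broken, so (S) is retained. Carbonate then forms the C2 enolate, which closes the ring by a 6-(enolendo)-exo-trig aldol addition to the C7 ketone (26), and loss of water with enolisation, completed by the acid, gives the benzene ring of 27. The closest known reaction type is the dioxinone thermolysis, alcohol capture and cycloaromatisation sequence used for late-stage construction of β-resorcylate esters, which copies polyketide biosynthesis. No stereocentre is created in 27, since the two sp3 ring centres of 26 are erased on aromatisation, and none of the four existing ones is α to a carbonyl that is enolised. Chemoselective capture, by the external alcohol and not by the internal enol hydroxyls (which would give a pyranone), is secured by an excess of 23 at high concentration and by the absence of any other free hydroxyl in 21. The C2-to-C7 aldol is preferred over the C6-to-C1 Claisen closure because the ketone C7 is more electrophilic than the ester C1 under mild carbonate base, and base is applied before acid so that C–C closure precedes any acid-promoted pyrone formation. β-Elimination of the acyloxy group at C9 would need deprotonation at C8 (pKa about 20), which should not compete with enolate formation at C2, C4 and C6 (pKa about 9 to 11) in an already anionic polyenolate. The 2,6-disubstituted benzoate ester is thus formed before the ring exists, and both phenols appear free without protecting groups.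

Step 14
Reactants: 27 benzyl (S)-3-({2-[(R)-2-({(R)-3-{[(R)-3,4-bis(benzyloxy)butanoyl]oxy}butanoyl}oxy)propyl]-4,6-dihydroxybenzoyl}oxy)butanoate
Product: 28 target
Conditions: H2 (1 atm), 10% Pd/C, EtOAc, rt
Reagents that add atoms: none
Why: Heterogeneous hydrogenolysis cleaves the benzyl ester and both benzyl ethers under neutral conditions at room temperature, which should avoid β-elimination, acyl shift and γ-lactonisation by the freed primary hydroxyl; the arene and the homobenzylic C–O bond are inert.

## Compound list

1 | (R)-benzyl glycidyl ether, (2R)-2-[(benzyloxy)methyl]oxirane | C1[C@@H](O1)COCc2ccccc2 | starting material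
2 | vinylmagnesium bromide | C=C[Mg]Br | starting material
3 | (R)-1-(benzyloxy)pent-4-en-2-ol | C=CC[C@@H](O)COCc1ccccc1 | intermediate
4 | (R)-4,5-bis(benzyloxy)pent-1-ene | C=CC[C@@H](OCc1ccccc1)COCc1ccccc1 | intermediate
5 | (R)-3,4-bis(benzyloxy)butanal (formed in the flask) | O=CC[C@@H](OCc1ccccc1)COCc1ccccc1 | intermediate
6 | (R)-3,4-bis(benzyloxy)butanoic acid | OC(=O)C[C@@H](OCc1ccccc1)COCc1ccccc1 | intermediate
7 | tert-butyl (R)-3-hydroxybutanoate | C[C@@H](O)CC(=O)OC(C)(C)C | starting material
8 | tert-butyl (R)-3-{[(R)-3,4-bis(benzyloxy)butanoyl]oxy}butanoate | C[C@H](CC(=O)OC(C)(C)C)OC(=O)C[C@@H](OCc1ccccc1)COCc1ccccc1 | intermediate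
9 | (R)-3-{[(R)-3,4-bis(benzyloxy)butanoyl]oxy}butanoic acid | C[C@H](CC(=O)O)OC(=O)C[C@@H](OCc1ccccc1)COCc1ccccc1 | intermediate
10 | tert-butyl (R)-3-{[(R)-3-{[(R)-3,4-bis(benzyloxy)butanoyl]oxy}butanoyl]oxy}butanoate | C[C@H](CC(=O)OC(C)(C)C)OC(=O)C[C@@H](C)OC(=O)C[C@@H](OCc1ccccc1)COCc1ccccc1 | intermediate
11 | (R)-3-{[(R)-3-{[(R)-3,4-bis(benzyloxy)butanoyl]oxy}butanoyl]oxy}butanoic acid | C[C@H](CC(=O)O)OC(=O)C[C@@H](C)OC(=O)C[C@@H](OCc1ccccc1)COCc1ccccc1 | intermediate
12 | Meldrum's acid, 2,2-dimethyl-1,3-dioxane-4,6-dione | CC1(C)OC(=O)CC(=O)O1 | starting material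
13 | allyl alcohol | C=CCO | starting material
14 | allyl hydrogen malonate, 3-(allyloxy)-3-oxopropanoic acid | OC(=O)CC(=O)OCC=C | intermediate
15 | 2,2,6-trimethyl-4H-1,3-dioxin-4-one | CC1=CC(=O)OC(C)(C)O1 | starting material
16 | allyl malonyl chloride, allyl 3-chloro-3-oxopropanoate (formed in the flask) | ClC(=O)CC(=O)OCC=C | intermediate
17 | allyl 4-(2,2-dimethyl-4-oxo-4H-1,3-dioxin-6-yl)-3-oxobutanoate | C=CCOC(=O)CC(=O)CC1=CC(=O)OC(C)(C)O1 | intermediate
18 | (R)-4-chloro-4-oxobutan-2-yl (R)-3-{[(R)-3,4-bis(benzyloxy)butanoyl]oxy}butanoate (formed in the flask) | C[C@H](CC(=O)Cl)OC(=O)C[C@@H](C)OC(=O)C[C@@H](OCc1ccccc1)COCc1ccccc1 | intermediate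
19 | allyl (5R)-5-({(R)-3-{[(R)-3,4-bis(benzyloxy)butanoyl]oxy}butanoyl}oxy)-2-[(2,2-dimethyl-4-oxo-4H-1,3-dioxin-6-yl)acetyl]-3-oxohexanoate | C=CCOC(=O)C(C(=O)CC1=CC(=O)OC(C)(C)O1)C(=O)C[C@@H](C)OC(=O)C[C@@H](C)OC(=O)C[C@@H](OCc1ccccc1)COCc1ccccc1 | intermediate
20 | (5R)-5-({(R)-3-{[(R)-3,4-bis(benzyloxy)butanoyl]oxy}butanoyl}oxy)-2-[(2,2-dimethyl-4-oxo-4H-1,3-dioxin-6-yl)acetyl]-3-oxohexanoic acid (formed in the flask) | OC(=O)C(C(=O)CC1=CC(=O)OC(C)(C)O1)C(=O)C[C@@H](C)OC(=O)C[C@@H](C)OC(=O)C[C@@H](OCc1ccccc1)COCc1ccccc1 | intermediate
21 | (R)-7-(2,2-dimethyl-4-oxo-4H-1,3-dioxin-6-yl)-4,6-dioxoheptan-2-yl (R)-3-{[(R)-3,4-bis(benzyloxy)butanoyl]oxy}butanoate | CC1(C)OC(=O)C=C(CC(=O)CC(=O)C[C@@H](C)OC(=O)C[C@@H](C)OC(=O)C[C@@H](OCc2ccccc2)COCc2ccccc2)O1 | intermediate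
22 | (S)-3-hydroxybutanoic acid | C[C@H](O)CC(=O)O | starting material
23 | benzyl (S)-3-hydroxybutanoate | C[C@H](O)CC(=O)OCc1ccccc1 | intermediate
24 | (R)-4,6,8,10-tetraoxodec-9-en-2-yl (R)-3-{[(R)-3,4-bis(benzyloxy)butanoyl]oxy}butanoate, the acylketene (formed in the flask) | O=C=CC(=O)CC(=O)CC(=O)C[C@@H](C)OC(=O)C[C@@H](C)OC(=O)C[C@@H](OCc1ccccc1)COCc1ccccc1 | intermediate
25 | benzyl (S)-3-{[(9R)-9-({(R)-3-{[(R)-3,4-bis(benzyloxy)butanoyl]oxy}butanoyl}oxy)-3,5,7-trioxodecanoyl]oxy}butanoate (formed in the flask) | C[C@H](CC(=O)O[C@H](C)CC(=O)CC(=O)CC(=O)CC(=O)O[C@@H](C)CC(=O)OCc1ccccc1)OC(=O)C[C@@H](OCc1ccccc1)COCc1ccccc1 | intermediate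
26 | benzyl (S)-3-({2-[(R)-2-({(R)-3-{[(R)-3,4-bis(benzyloxy)butanoyl]oxy}butanoyl}oxy)propyl]-2-hydroxy-4,6-dioxocyclohexane-1-carbonyl}oxy)butanoate, the aldol adduct (formed in the flask) | O=C1CC(=O)CC(O)(C[C@@H](C)OC(=O)C[C@@H](C)OC(=O)C[C@@H](OCc2ccccc2)COCc2ccccc2)C1C(=O)O[C@@H](C)CC(=O)OCc1ccccc1 | intermediate
27 | benzyl (S)-3-({2-[(R)-2-({(R)-3-{[(R)-3,4-bis(benzyloxy)butanoyl]oxy}butanoyl}oxy)propyl]-4,6-dihydroxybenzoyl}oxy)butanoate | C[C@H](CC(=O)O[C@H](C)Cc1cc(O)cc(O)c1C(=O)O[C@@H](C)CC(=O)OCc1ccccc1)OC(=O)C[C@@H](OCc1ccccc1)COCc1ccccc1 | intermediate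
28 | (S)-3-({2-[(R)-2-({(R)-3-{[(R)-3,4-dihydroxybutanoyl]oxy}butanoyl}oxy)propyl]-4,6-dihydroxybenzoyl}oxy)butanoic acid | C[C@H](CC(=O)O[C@H](C)Cc1cc(O)cc(O)c1C(=O)O[C@@H](C)CC(=O)O)OC(=O)C[C@@H](O)CO | target

## Step count and least certain steps

Total step count: 14. Longest linear sequence: 11 steps (steps 1 to 7, 10, 11, 13, 14). Steps 8, 9 and 12 are side branches.

Step 13 (key step). Capture of the acylketene by the hindered secondary hydroxyl of 23 may be too slow, so that intramolecular O-acylation by an enol hydroxyl (pyranone formation) or ketene dimerisation takes over. The carbonate may also trigger β-elimination in the hydroxybutanoate ester being formed. Fallback: the route leaves at 21 and comes back at 27. Compound 21 is thermolysed in toluene with a large excess of the unhindered primary alcohol 13, which gives, through 24, the allyl 3,5,7-trioxo ester F1. The same base and acid treatment aromatises it to the allyl resorcylate F2. Palladium(0)/morpholine deallylation gives the free resorcylic acid F3. A Mitsunobu esterification (DIAD, tris(3-chlorophenyl)phosphine, PhMe, 0 °C), which is selective for the carboxyl group over the phenols, then joins F3 to benzyl (R)-3-hydroxybutanoate F4, made as in step 12 from commercial (R)-3-hydroxybutanoic acid. The carbinol carbon is inverted, which gives the (S) ester 27.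

Step 10. Pyridine may dehydrochlorinate 18 to a ketene and so start E1cB loss of the β-carboxylate. Acylation may also go to the oxygen of the magnesium enolate. Fallback: the route leaves at 11 and 15 and comes back at 21 by aldol addition and oxidation in place of acylation. Borane–dimethyl sulfide reduces the carboxyl group of 11 selectively to the primary alcohol F5, and Dess–Martin oxidation gives the aldehyde F6. Separately, 15 is acetylated (LiHMDS, then acetyl chloride) to the keto-dioxinone F7. The dianion of F7 (LDA, THF, −78 °C) adds through its terminal carbon to F6 to give the β-hydroxy ketone F8 as a mixture of carbinol epimers. A second Dess–Martin oxidation removes the new centre and gives 21.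

Step 11. Morpholine may cause β-elimination of the acyloxy group next to the ketone or retro-Claisen deacylation of the triacylmethane, and 21 may decompose on silica. Fallback: the route leaves at 11 and comes back at 21 by a direct Claisen condensation with no allyl ester. Compound 11 is converted (EDC, N,O-dimethylhydroxylamine hydrochloride, N-methylmorpholine) into the Weinreb amide F9. F9 is added at −78 °C to the dianion of keto-dioxinone F7 from the fallback to step 10. The chelated tetrahedral adduct should hold until the acidic quench, which keeps the β-acyloxy ketone away from base, and 21 is released on work-up.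

Step 9. Proton transfer from the acidic methylene of 16 to the dienolate may quench the nucleophile and send 16 to a ketene, and O-acylation or double acylation may compete. Fallback: the route leaves at 15 and 14 and comes back at 17 by a decarboxylative Claisen condensation of the Masamune–Brooks type. The lithium dienolate of 15 is carboxylated with carbon dioxide to (2,2-dimethyl-4-oxo-4H-1,3-dioxin-6-yl)acetic acid F10. Carbonyldiimidazole converts F10 into the acyl imidazolide F11. F11 is then treated with the magnesium enolate of 14 (MgCl2, Et3N, THF), and C-acylation with loss of CO2 gives 17.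

Further compounds
F1 | step 13 | allyl (9R)-9-({(R)-3-{[(R)-3,4-bis(benzyloxy)butanoyl]oxy}butanoyl}oxy)-3,5,7-trioxodecanoate | C[C@H](CC(=O)O[C@H](C)CC(=O)CC(=O)CC(=O)CC(=O)OCC=C)OC(=O)C[C@@H](OCc1ccccc1)COCc1ccccc1
F2 | step 13 | allyl 2-[(R)-2-({(R)-3-{[(R)-3,4-bis(benzyloxy)butanoyl]oxy}butanoyl}oxy)propyl]-4,6-dihydroxybenzoate | C[C@H](CC(=O)O[C@H](C)Cc1cc(O)cc(O)c1C(=O)OCC=C)OC(=O)C[C@@H](OCc1ccccc1)COCc1ccccc1
F3 | step 13 | 2-[(R)-2-({(R)-3-{[(R)-3,4-bis(benzyloxy)butanoyl]oxy}butanoyl}oxy)propyl]-4,6-dihydroxybenzoic acid | C[C@H](CC(=O)O[C@H](C)Cc1cc(O)cc(O)c1C(=O)O)OC(=O)C[C@@H](OCc1ccccc1)COCc1ccccc1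
F4 | step 13 | benzyl (R)-3-hydroxybutanoate | C[C@@H](O)CC(=O)OCc1ccccc1
F5 | step 10 | (R)-4-hydroxybutan-2-yl (R)-3-{[(R)-3,4-bis(benzyloxy)butanoyl]oxy}butanoate | C[C@H](CCO)OC(=O)C[C@@H](C)OC(=O)C[C@@H](OCc1ccccc1)COCc1ccccc1
F6 | step 10 | (R)-4-oxobutan-2-yl (R)-3-{[(R)-3,4-bis(benzyloxy)butanoyl]oxy}butanoate | C[C@H](CC=O)OC(=O)C[C@@H](C)OC(=O)C[C@@H](OCc1ccccc1)COCc1ccccc1
F7 | step 10 | 2,2-dimethyl-6-(2-oxopropyl)-4H-1,3-dioxin-4-one | CC(=O)CC1=CC(=O)OC(C)(C)O1
F8 | step 10 | (2R)-7-(2,2-dimethyl-4-oxo-4H-1,3-dioxin-6-yl)-4-hydroxy-6-oxoheptan-2-yl (R)-3-{[(R)-3,4-bis(benzyloxy)butanoyl]oxy}butanoate | C[C@H](CC(O)CC(=O)CC1=CC(=O)OC(C)(C)O1)OC(=O)C[C@@H](C)OC(=O)C[C@@H](OCc2ccccc2)COCc2ccccc2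
F9 | step 11 | (R)-4-[methoxy(methyl)amino]-4-oxobutan-2-yl (R)-3-{[(R)-3,4-bis(benzyloxy)butanoyl]oxy}butanoate | C[C@H](CC(=O)N(C)OC)OC(=O)C[C@@H](C)OC(=O)C[C@@H](OCc1ccccc1)COCc1ccccc1
F10 | step 9 | (2,2-dimethyl-4-oxo-4H-1,3-dioxin-6-yl)acetic acid | OC(=O)CC1=CC(=O)OC(C)(C)O1
F11 | step 9 | 6-[2-(1H-imidazol-1-yl)-2-oxoethyl]-2,2-dimethyl-4H-1,3-dioxin-4-one | O=C(CC1=CC(=O)OC(C)(C)O1)n1ccnc1
A1 | alternative 1 | 2,4-bis(benzyloxy)-6-[(2R)-2-{[tert-butyl(dimethyl)silyl]oxy}propyl]benzoic acid | C[C@H](Cc1cc(OCc2ccccc2)cc(OCc2ccccc2)c1C(=O)O)O[Si](C)(C)C(C)(C)C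
A2 | alternative 1 | benzyl (S)-3-({2,4-bis(benzyloxy)-6-[(2R)-2-{[tert-butyl(dimethyl)silyl]oxy}propyl]benzoyl}oxy)butanoate | C[C@H](Cc1cc(OCc2ccccc2)cc(OCc2ccccc2)c1C(=O)O[C@@H](C)CC(=O)OCc1ccccc1)O[Si](C)(C)C(C)(C)C
A3 | alternative 2 | (R)-6,8-bis(benzyloxy)-3-methylisochroman-1-one | C[C@@H]1Cc2cc(OCc3ccccc3)cc(OCc3ccccc3)c2C(=O)O1
A4 | alternative 3 | benzyl (S)-3-{[(R)-5-({(R)-3-{[(R)-3,4-bis(benzyloxy)butanoyl]oxy}butanoyl}oxy)hex-2-ynoyl]oxy}butanoate | C[C@H](CC(=O)O[C@H](C)CC#CC(=O)O[C@@H](C)CC(=O)OCc1ccccc1)OC(=O)C[C@@H](OCc1ccccc1)COCc1ccccc1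
A5 | alternative 3 | 1,3-bis(trimethylsilyloxy)cyclohexa-1,3-diene | C[Si](C)(C)OC1=CC(=CCC1)O[Si](C)(C)C
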